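**Plan**

- Cuts, in retrosynthetic order: the Cα=Cβ bond of the ring A/ring B enone (Claisen–Schmidt); the C1'–C6' bond of ring A', which unfolds the resorcinol into a 2-(cinnamoylmethyl)-5-aryloxy-4-pyranone; the CH2–C(=O) bond of that side chain (acylation of a pyranone 2-methyl carbanion); the O–C(ring B) bond of the diaryl ether (SNAr).
- Enabling feature: C2'–C6' of ring A', with oxygen on C2', C4' and C5', are C2–C6 of kojic acid with its ring oxygen, its C4 carbonyl oxygen and its 5-hydroxyl oxygen; the exocyclic carbon on pyranone C2 is C1', the carbon that carries the cinnamoyl group.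
- Forward order: kojic acid is reduced to the 2-methylpyranone, ring B is attached through oxygen and its aldehyde masked, the ring B' cinnamoyl unit is joined to the methyl group, and alkali then opens the pyranone and refolds the chain into ring A', the only ring that is built.
- The ring B aldehyde is then released and condensed with the ring A acetophenone, and acid removes the two MOM ethers.
- Stereochemistry: the target has no stereocentre; the ring B' enone keeps the E geometry of (E)-p-coumaric acid, and the ring A/ring B enone forms E under the equilibrating E1cB dehydration of the Claisen–Schmidt step.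

Key step: step 8

Remark: primed locants belong to the chalcone that contains ring A' and ring B'; the 1,3-dicarbonyl compounds of steps 7 and 8 are drawn as keto forms although they should exist largely as enols or enolates.

**Route**

Step 1
Reactants: 1 kojic acid
Product: 2 2-(chloromethyl)-5-hydroxy-4H-pyran-4-one (chlorokojic acid)
Conditions: SOCl2 (neat), 0 °C → rt
Reagents that add atoms: thionyl chloride, O=S(Cl)Cl
Why: Deoxychlorination of the primary alcohol through its chlorosulfite is the standard entry to chlorokojic acid, and the acidic enolic 5-OH is not chlorinated.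

Step 2
Reactants: 2 2-(chloromethyl)-5-hydroxy-4H-pyran-4-one
Product: 3 5-hydroxy-2-methyl-4H-pyran-4-one (allomaltol)
Conditions: Zn dust, conc. HCl, H2O, 70 °C
Reagents that add atoms: none
Why: Dissolving-metal reductive dehalogenation of the activated C–Cl bond by zinc in acid is the classical reduction of chlorokojic acid to allomaltol and leaves the pyranone ring intact.

Step 3
Reactants: 3 5-hydroxy-2-methyl-4H-pyran-4-one; 4 4-fluorobenzaldehyde
Product: 5 4-[(6-methyl-4-oxo-4H-pyran-3-yl)oxy]benzaldehyde
Conditions: K2CO3, DMF, 100 °C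
Reagents that add atoms: none
Why: Nucleophilic aromatic substitution (SNAr, addition–elimination) in which the pyranone olate displaces the fluoride para to the formyl group through a Meisenheimer intermediate should give the diaryl-type ether.

Step 4
Reactants: 5 4-[(6-methyl-4-oxo-4H-pyran-3-yl)oxy]benzaldehyde
Product: 6 5-[4-(1,3-dioxolan-2-yl)phenoxy]-2-methyl-4H-pyran-4-one
Conditions: HOCH2CH2OH, p-TsOH·H2O (cat.), toluene, reflux, Dean–Stark
Reagents that add atoms: ethylene glycol, OCCO
Why: Acid-catalysed acetalisation with azeotropic removal of water masks the aldehyde against the carbanion of step 7 and the alkali of step 8, while the pyranone carbonyl, a vinylogous ester, does not ketalise.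

Step 5
Reactants: 7 (E)-p-coumaric acid
Product: 8 (E)-3-(4-hydroxyphenyl)-N-methoxy-N-methylprop-2-enamide
Conditions: MeNH(OMe)·HCl, EDC·HCl, HOBt (cat.), iPr2NEt, DMF, 0 °C → rt
Reagents that add atoms: N,O-dimethylhydroxylamine hydrochloride, CNOC.Cl
Why: Carbodiimide amide coupling through the HOBt active ester gives the Weinreb amide without phenol protection, since any aryl ester formed is aminolysed, and the E alkene is untouched.

Step 6
Reactants: 8 (E)-3-(4-hydroxyphenyl)-N-methoxy-N-methylprop-2-enamide
Product: 9 (E)-N-methoxy-3-[4-(methoxymethoxy)phenyl]-N-methylprop-2-enamide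
Conditions: MOMCl, iPr2NEt, CH2Cl2, 0 °C → rt
Reagents that add atoms: chloromethyl methyl ether, COCCl
Why: Williamson-type O-alkylation of the phenol gives a MOM ether that is inert to the strong bases of steps 7, 8 and 11 and falls off with acid at the end.

Step 7
Reactants: 6 5-[4-(1,3-dioxolan-2-yl)phenoxy]-2-methyl-4H-pyran-4-one; 9 (E)-N-methoxy-3-[4-(methoxymethoxy)phenyl]-N-methylprop-2-enamide
Product: 11 (E)-1-{5-[4-(1,3-dioxolan-2-yl)phenoxy]-4-oxo-4H-pyran-2-yl}-4-[4-(methoxymethoxy)phenyl]but-3-en-2-one, via lithium dienolate 10 (not isolated)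
Conditions: LiN(SiMe3)2 (2.2 equiv), THF, −78 °C; then 9, −78 → 0 °C; AcOH
Reagents that add atoms: none
Why: Vinylogous deprotonation of the 2-methyl group, the most acidic C–H of the 4-pyranone, gives dienolate 10, which is C-acylated by the Weinreb amide in a crossed Claisen-type condensation; the chelated tetrahedral adduct and the second equivalent of base prevent over-addition and quenching by the more acidic product, and the amide favours 1,2- over 1,4-attack.

Step 8
Reactants: 11 (E)-1-{5-[4-(1,3-dioxolan-2-yl)phenoxy]-4-oxo-4H-pyran-2-yl}-4-[4-(methoxymethoxy)phenyl]but-3-en-2-one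
Product: 14 (E)-1-{5-[4-(1,3-dioxolan-2-yl)phenoxy]-2,4-dihydroxyphenyl}-3-[4-(methoxymethoxy)phenyl]prop-2-en-1-one, via open-chain keto aldehyde 12 (not isolated), via cyclic aldol 13 (not isolated)
Conditions: KOH (5 equiv), MeOH–H2O (3:1, degassed), Ar, rt → 45 °C; then AcOH to pH 6, 0 °C
Reagents that add atoms: none
Why: Proposed new method: hydroxide adds to the unsubstituted C6 of the vinylogous ester of 11 and the ring oxygen leaves as the enolate oxygen on C2', which unmasks the α-aryloxy β-keto aldehyde 12; its C1' carbon, activated by the C2' ketone and the cinnamoyl ketone, attacks the aldehyde carbon C6' to give aldol 13, and loss of water followed by enolisation of the C2' and C4' ketones gives the resorcinol ring of 14, the whole being an isomerisation driven by aromatisation. The closest known reaction type is the alkali-induced opening of 2,6-dimethyl-4-pyranone to heptane-2,4,6-trione and its aldol recyclisation to orcinol, together with the aldol cyclisation of open-chain tetraketones to acylresorcinols; it has not been shown for a 5-aryloxy-4-pyranone with a free C6–H, where the acceptor is an aldehyde. Ring A' closes in a 6-(enolexo)-exo-trig aldol addition of C1' to C6'. No lasting stereocentre is formed, since the sp3 centres of 12 and 13 disappear on aromatisation, and the E enone is not touched. The step needs the C1'–C6' pairing and not the aldol of C5' onto the cinnamoyl carbonyl or a deformylation: the aldol additions are reversible in aqueous alkali, the formyl carbon is the most electrophilic carbonyl carbon of the chain and is held as its enolate against retro-Claisen loss, and only the C1'–C6' ring can dehydrate and aromatise without breaking a C–C bond, so it is the irreversible exit. The dioxolane and the MOM ether are inert to alkali, the enolised β-diketone shields the enone from hydroxide, and exclusion of air protects the electron-rich polyenolates.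

Step 9
Reactants: 14 (E)-1-{5-[4-(1,3-dioxolan-2-yl)phenoxy]-2,4-dihydroxyphenyl}-3-[4-(methoxymethoxy)phenyl]prop-2-en-1-one
Product: 15 4-{2,4-dihydroxy-5-[(E)-3-(4-(methoxymethoxy)phenyl)prop-2-enoyl]phenoxy}benzaldehyde
Conditions: p-TsOH·H2O (cat.), acetone–H2O (10:1), rt
Reagents that add atoms: water, O
Why: Acid-catalysed acetal hydrolysis of the dioxolane of an electron-rich aryl aldehyde should proceed under conditions far milder than those that cleave an aryl MOM ether or cyclise a 2'-hydroxychalcone to a flavanone.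

Step 10
Reactants: 16 2,4-dihydroxyacetophenone
Product: 17 1-[2-hydroxy-4-(methoxymethoxy)phenyl]ethanone
Conditions: MOMCl (1.1 equiv), K2CO3, acetone, 0 °C → rt
Reagents that add atoms: chloromethyl methyl ether, COCCl
Why: Regioselective Williamson etherification protects the more acidic, non-chelated 4-OH, while the 2-OH stays hydrogen-bonded to the ketone and unreactive.

Step 11
Reactants: 15 4-{2,4-dihydroxy-5-[(E)-3-(4-(methoxymethoxy)phenyl)prop-2-enoyl]phenoxy}benzaldehyde; 17 1-[2-hydroxy-4-(methoxymethoxy)phenyl]ethanone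
Product: 19 (E)-3-(4-{2,4-dihydroxy-5-[(E)-3-(4-(methoxymethoxy)phenyl)prop-2-enoyl]phenoxy}phenyl)-1-[2-hydroxy-4-(methoxymethoxy)phenyl]prop-2-en-1-one, via aldol adduct 18 (not isolated)
Conditions: KOH (50% aq, excess), EtOH, Ar, 0 °C → rt; then AcOH to pH 6, 0 °C
Reagents that add atoms: none
Why: Claisen–Schmidt condensation (crossed aldol to 18, then E1cB dehydration) of the non-enolisable aldehyde 15 with the enolate of 17 gives the E enone under equilibrating conditions, and the ring A' chalcone is shielded from Michael addition and retro-aldol cleavage as its electron-rich phenolate.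

Step 12
Reactants: 19 (E)-3-(4-{2,4-dihydroxy-5-[(E)-3-(4-(methoxymethoxy)phenyl)prop-2-enoyl]phenoxy}phenyl)-1-[2-hydroxy-4-(methoxymethoxy)phenyl]prop-2-en-1-one
Product: 20 (E)-1-(2,4-dihydroxyphenyl)-3-(4-{2,4-dihydroxy-5-[(E)-3-(4-hydroxyphenyl)prop-2-enoyl]phenoxy}phenyl)prop-2-en-1-one (target)
Conditions: 3 M aq HCl, MeOH, 50 °C
Reagents that add atoms: none
Why: Acid-catalysed acetal exchange in methanol cleaves both aryl MOM ethers as dimethoxymethane, and a short reaction time at moderate temperature should limit acid-promoted cyclisation of the 2'-hydroxychalcones to flavanones.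

**Compound list**

1 | kojic acid, 5-hydroxy-2-(hydroxymethyl)-4H-pyran-4-one | OCc1cc(=O)c(O)co1 | starting material
2 | 2-(chloromethyl)-5-hydroxy-4H-pyran-4-one | ClCc1cc(=O)c(O)co1 | intermediate
3 | 5-hydroxy-2-methyl-4H-pyran-4-one (allomaltol) | Cc1cc(=O)c(O)co1 | intermediate
4 | 4-fluorobenzaldehyde | O=Cc1ccc(F)cc1 | starting material
5 | 4-[(6-methyl-4-oxo-4H-pyran-3-yl)oxy]benzaldehyde | Cc1cc(=O)c(Oc2ccc(C=O)cc2)co1 | intermediate
6 | 5-[4-(1,3-dioxolan-2-yl)phenoxy]-2-methyl-4H-pyran-4-one | Cc1cc(=O)c(Oc2ccc(C3OCCO3)cc2)co1 | intermediate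
7 | (E)-p-coumaric acid | O=C(O)/C=C/c1ccc(O)cc1 | starting material
8 | (E)-3-(4-hydroxyphenyl)-N-methoxy-N-methylprop-2-enamide | CON(C)C(=O)/C=C/c1ccc(O)cc1 | intermediate
9 | (E)-N-methoxy-3-[4-(methoxymethoxy)phenyl]-N-methylprop-2-enamide | CON(C)C(=O)/C=C/c1ccc(OCOC)cc1 | intermediate
10 | lithium dienolate of 6, lithium 5-[4-(1,3-dioxolan-2-yl)phenoxy]-2-methylidene-2H-pyran-4-olate (not isolated) | C=C1C=C(O[Li])C(Oc2ccc(C3OCCO3)cc2)=CO1 | intermediate
11 | (E)-1-{5-[4-(1,3-dioxolan-2-yl)phenoxy]-4-oxo-4H-pyran-2-yl}-4-[4-(methoxymethoxy)phenyl]but-3-en-2-one | O=C(Cc1cc(=O)c(Oc2ccc(C3OCCO3)cc2)co1)/C=C/c1ccc(OCOC)cc1 | intermediate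
12 | (E)-2-[4-(1,3-dioxolan-2-yl)phenoxy]-9-[4-(methoxymethoxy)phenyl]-3,5,7-trioxonon-8-enal, racemic at C2, present as enolates (not isolated) | O=CC(Oc1ccc(C2OCCO2)cc1)C(=O)CC(=O)CC(=O)/C=C/c1ccc(OCOC)cc1 | intermediate
13 | 4-[4-(1,3-dioxolan-2-yl)phenoxy]-5-hydroxy-6-[(E)-3-(4-(methoxymethoxy)phenyl)prop-2-enoyl]cyclohexane-1,3-dione, mixture of stereoisomers (not isolated) | O=C(/C=C/c1ccc(OCOC)cc1)C1C(O)C(Oc2ccc(C3OCCO3)cc2)C(=O)CC1=O | intermediate
14 | (E)-1-{5-[4-(1,3-dioxolan-2-yl)phenoxy]-2,4-dihydroxyphenyl}-3-[4-(methoxymethoxy)phenyl]prop-2-en-1-one | O=C(/C=C/c1ccc(OCOC)cc1)c1cc(Oc2ccc(C3OCCO3)cc2)c(O)cc1O | intermediate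
15 | 4-{2,4-dihydroxy-5-[(E)-3-(4-(methoxymethoxy)phenyl)prop-2-enoyl]phenoxy}benzaldehyde | O=Cc1ccc(Oc2cc(C(=O)/C=C/c3ccc(OCOC)cc3)c(O)cc2O)cc1 | intermediate
16 | 2,4-dihydroxyacetophenone | CC(=O)c1ccc(O)cc1O | starting material
17 | 1-[2-hydroxy-4-(methoxymethoxy)phenyl]ethanone | CC(=O)c1ccc(OCOC)cc1O | intermediate
18 | 3-(4-{2,4-dihydroxy-5-[(E)-3-(4-(methoxymethoxy)phenyl)prop-2-enoyl]phenoxy}phenyl)-3-hydroxy-1-[2-hydroxy-4-(methoxymethoxy)phenyl]propan-1-one, racemic (not isolated) | O=C(CC(O)c1ccc(Oc2cc(C(=O)/C=C/c3ccc(OCOC)cc3)c(O)cc2O)cc1)c1ccc(OCOC)cc1O | intermediate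
19 | (E)-3-(4-{2,4-dihydroxy-5-[(E)-3-(4-(methoxymethoxy)phenyl)prop-2-enoyl]phenoxy}phenyl)-1-[2-hydroxy-4-(methoxymethoxy)phenyl]prop-2-en-1-one | O=C(/C=C/c1ccc(Oc2cc(C(=O)/C=C/c3ccc(OCOC)cc3)c(O)cc2O)cc1)c1ccc(OCOC)cc1O | intermediate
20 | (E)-1-(2,4-dihydroxyphenyl)-3-(4-{2,4-dihydroxy-5-[(E)-3-(4-hydroxyphenyl)prop-2-enoyl]phenoxy}phenyl)prop-2-en-1-one | O=C(/C=C/c1ccc(Oc2cc(C(=O)/C=C/c3ccc(O)cc3)c(O)cc2O)cc1)c1ccc(O)cc1O | target

**Count and risks**

Total step count: 12. Longest linear sequence: 9 steps (steps 1, 2, 3, 4, 7, 8, 9, 11, 12).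

Steps most likely to fail:

Step 8. The ring opening may stall at the delocalised side-chain anion of 11, or the opened chain may lose its formyl group by retro-Claisen cleavage or fold through C5' onto the cinnamoyl carbonyl, so that ring A' does not form. The fallback takes ring A' from an existing benzene ring by known reactions. It sets out from 4: SNAr with commercial 2,4-dimethoxyphenol (K2CO3, DMF, 120 °C) should give 4-(2,4-dimethoxyphenoxy)benzaldehyde F1. Friedel–Crafts acetylation (AcCl, SnCl4, CH2Cl2, −10 °C) para to the 2-methoxy group should give 4-(5-acetyl-2,4-dimethoxyphenoxy)benzaldehyde F2. BBr3 (CH2Cl2, −78 °C → rt) should cleave both methyl ethers to 4-(5-acetyl-2,4-dihydroxyphenoxy)benzaldehyde F3. Chemoselective acetalisation of the aldehyde (ethylene glycol, p-TsOH cat., toluene, Dean–Stark; the hydrogen-bonded aryl ketone stays) should give 1-{5-[4-(1,3-dioxolan-2-yl)phenoxy]-2,4-dihydroxyphenyl}ethanone F4. Claisen–Schmidt condensation of F4 with 4-(methoxymethoxy)benzaldehyde (KOH, EtOH–H2O, rt) comes back to the route at 14.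

Step 7. The soft dienolate 10 may add in conjugate fashion to the enamide, or acyl transfer may be slow and incomplete, so that little C-acylated diketone forms. The fallback replaces acylation by aldol addition and oxidation. It sets out from 9 and 6: reduction of 9 with i-Bu2AlH (THF, −78 °C) should give (E)-3-[4-(methoxymethoxy)phenyl]prop-2-enal F5. Dienolate 10, made from 6 as before, should add 1,2 to this enal at −78 °C to give racemic (E)-5-[4-(1,3-dioxolan-2-yl)phenoxy]-2-{2-hydroxy-4-[4-(methoxymethoxy)phenyl]but-3-en-1-yl}-4H-pyran-4-one F6. Oxidation of the allylic alcohol with MnO2 (CH2Cl2, rt) or Dess–Martin periodinane comes back to the route at 11.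

Step 3. The pyranone olate is a weak oxygen nucleophile, and its C6 carbon can add to the aldehyde of 4 in an aldol-type hydroxyalkylation, so that C-alkylation may outrun the SNAr. The fallback forms the C–O bond by copper catalysis with an aldehyde-free partner. It sets out from 3: Ullmann-type coupling with commercial 2-(4-bromophenyl)-1,3-dioxolane (CuI, picolinic acid, K3PO4, DMSO, 90 °C) should give 6 directly, which also makes step 4 unnecessary; no compound outside the route is formed (F0).

**Further compounds**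

F1 | step 8 | 4-(2,4-dimethoxyphenoxy)benzaldehyde | COc1ccc(Oc2ccc(C=O)cc2)c(OC)c1
F2 | step 8 | 4-(5-acetyl-2,4-dimethoxyphenoxy)benzaldehyde | CC(=O)c1cc(Oc2ccc(C=O)cc2)c(OC)cc1OC
F3 | step 8 | 4-(5-acetyl-2,4-dihydroxyphenoxy)benzaldehyde | CC(=O)c1cc(Oc2ccc(C=O)cc2)c(O)cc1O
F4 | step 8 | 1-{5-[4-(1,3-dioxolan-2-yl)phenoxy]-2,4-dihydroxyphenyl}ethanone | CC(=O)c1cc(Oc2ccc(C3OCCO3)cc2)c(O)cc1O
F5 | step 7 | (E)-3-[4-(methoxymethoxy)phenyl]prop-2-enal | O=C/C=C/c1ccc(OCOC)cc1
F6 | step 7 | (E)-5-[4-(1,3-dioxolan-2-yl)phenoxy]-2-{2-hydroxy-4-[4-(methoxymethoxy)phenyl]but-3-en-1-yl}-4H-pyran-4-one, racemic | OC(Cc1cc(=O)c(Oc2ccc(C3OCCO3)cc2)co1)/C=C/c1ccc(OCOC)cc1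
F0 | step 3 | none | none
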